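**Retrosynthetic overview**

1. The last bond made is C11=C12 (Wittig), joining a ring A C15 hydroxy enynal (C1–C11) to a ring B C25 hexaenyl phosphonium salt (C12–C6'). The C25 salt comes from (R)-α-ionone, a vinyl Grignard reagent and the C10 dialdehyde by two phosphonium salt/Wittig cycles.
2. The plan rests on the C5=C6–C7≡C8–C9(CH3)=C10 ene-yne-ene of ring A. Its 9E geometry is labile once the alkyne exists, and C6 is buried between the C1 gem-dimethyl group and the C5 methyl group.
3. The C7≡C8 bond is therefore released from a 1,1-dibromoalkene whose other carbon carries ring A C6 and the E-configured C9 alkenyl group. A carbenoid 1,2-shift (Fritsch–Buttenberg–Wiechell) forms C6–C7 and the triple bond in one operation.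
4. The dibromoalkene comes from the cross-conjugated dienone. The dienone is made by Nozaki–Hiyama–Kishi coupling of the ring A enol triflate with an E-configured C5 enal, then oxidation. The triflate comes from ketoisophorone, with the C3 centre set by enzymatic ene reduction followed by substrate-directed hydride reduction.
5. No ring is formed in the route: ring A is the six-membered ring of ketoisophorone and ring B that of (R)-α-ionone.

Key step: step 9

Remark: (R)-α-ionone of high enantiomeric purity, the C10 dialdehyde and 2-(triphenylphosphoranylidene)propanal are taken as purchasable; positions are cited in carotenoid numbering (unprimed for the ring A half, primed for the ring B half).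

**Route**

Step 1
Reactants: 1 ketoisophorone (2,6,6-trimethylcyclohex-2-ene-1,4-dione)
Product: 2 (6R)-2,2,6-trimethylcyclohexane-1,4-dione
Conditions: ene-reductase (old yellow enzyme 1), NADP+ (cat.), glucose dehydrogenase, D-glucose, phosphate buffer pH 7, 30 °C
Reagents that add atoms: none
Why: Flavin-dependent ene-reductases reduce the activated ring C=C bond by trans addition of hydride and a proton (asymmetric biocatalytic conjugate reduction), which should set the methyl-bearing centre as 6R; this centre steers step 2 and is erased in step 4.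

Step 2
Reactants: 2 (6R)-2,2,6-trimethylcyclohexane-1,4-dione
Product: 3 (4R,6R)-4-hydroxy-2,2,6-trimethylcyclohexan-1-one
Conditions: LiBH(s-Bu)3 (1.05 equiv), THF, −78 °C; then H2O
Reagents that add atoms: none
Why: Chemo- and diastereoselective hydride reduction: the C1 carbonyl is shielded by its CMe2 and CHMe neighbours, and the bulky borohydride attacks C4 equatorially, away from the axial C2 methyl group, to give the axial alcohol trans to the C6 methyl group, which is the 4R centre (C3 of the target).

Step 3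
Reactants: 3 (4R,6R)-4-hydroxy-2,2,6-trimethylcyclohexan-1-one
Product: 4 (4R,6R)-4-(tert-butyldimethylsilyloxy)-2,2,6-trimethylcyclohexan-1-one
Conditions: TBSCl, imidazole, DMF, rt
Reagents that add atoms: tert-butyldimethylsilyl chloride, CC(C)(C)[Si](C)(C)Cl
Why: Standard silylation of a secondary alcohol, which masks the hydroxyl group for the enolate, organochromium and organolithium steps that follow.

Step 4
Reactants: 4 (4R,6R)-4-(tert-butyldimethylsilyloxy)-2,2,6-trimethylcyclohexan-1-one
Product: 6 (4R)-4-(tert-butyldimethylsilyloxy)-2,6,6-trimethylcyclohex-1-en-1-yl trifluoromethanesulfonate, via lithium enolate 5 (not isolated)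
Conditions: LiN(i-Pr)2, THF, −78 → 0 °C; then PhNTf2, 0 °C → rt
Reagents that add atoms: N-phenylbis(trifluoromethanesulfonimide), O=S(=O)(N(c1ccccc1)S(=O)(=O)C(F)(F)F)C(F)(F)F
Why: C6 carries the only α-hydrogen, so a single enolate forms and is O-sulfonylated (enol triflate formation); the C6 centre is erased on purpose and the γ-silyloxy centre cannot be eliminated or epimerised.

Step 5
Reactants: 7 (tert-butyldimethylsilyloxy)acetaldehyde, 8 2-(triphenylphosphoranylidene)propanal
Product: 9 (2E)-4-(tert-butyldimethylsilyloxy)-2-methylbut-2-enal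
Conditions: toluene, 80 °C
Reagents that add atoms: none
Why: Wittig olefination with a formyl-stabilised ylide is reliably E-selective, so the future 9E geometry is fixed on a small fragment that can be purified.

Step 6
Reactants: 6 (4R)-4-(tert-butyldimethylsilyloxy)-2,6,6-trimethylcyclohex-1-en-1-yl trifluoromethanesulfonate, 9 (2E)-4-(tert-butyldimethylsilyloxy)-2-methylbut-2-enal
Product: 11 (2E)-4-(tert-butyldimethylsilyloxy)-1-[(4R)-4-(tert-butyldimethylsilyloxy)-2,6,6-trimethylcyclohex-1-en-1-yl]-2-methylbut-2-en-1-ol (both C1 epimers), via ring A alkenylchromium dichloride 10 (not isolated)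
Conditions: CrCl2 (4 equiv), NiCl2 (2 mol%), DMF, rt
Reagents that add atoms: none
Why: Nozaki–Hiyama–Kishi coupling: zerovalent nickel inserts into the C–OTf bond, transmetalation gives an alkenyl species of trivalent chromium that adds 1,2 to the enal and tolerates silyl ethers; the carbinol centre forms without control and is removed in step 7.

Step 7
Reactants: 11 (2E)-4-(tert-butyldimethylsilyloxy)-1-[(4R)-4-(tert-butyldimethylsilyloxy)-2,6,6-trimethylcyclohex-1-en-1-yl]-2-methylbut-2-en-1-ol
Product: 12 (2E)-4-(tert-butyldimethylsilyloxy)-1-[(4R)-4-(tert-butyldimethylsilyloxy)-2,6,6-trimethylcyclohex-1-en-1-yl]-2-methylbut-2-en-1-one (cross-conjugated dienone)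
Conditions: Dess–Martin periodinane, CH2Cl2, 0 °C → rt
Reagents that add atoms: none
Why: Dess–Martin oxidation of a doubly allylic secondary alcohol gives the dienone under mild, non-isomerising conditions, and the E enone is also the thermodynamically preferred isomer.

Step 8
Reactants: 12 cross-conjugated dienone, 13 carbon tetrabromide
Product: 14 (4R)-1-[(3E)-1,1-dibromo-5-(tert-butyldimethylsilyloxy)-3-methylpenta-1,3-dien-2-yl]-4-(tert-butyldimethylsilyloxy)-2,6,6-trimethylcyclohex-1-ene (gem-dibromoalkene)
Conditions: PPh3, Zn dust, CH2Cl2, rt (ylide formation); then 12, rt → 40 °C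
Reagents that add atoms: none
Why: Ramirez (Corey–Fuchs) dibromoolefination, a Wittig reaction of Ph3P=CBr2 with a ketone that has no α-hydrogen; the CBr2 terminus is symmetric, so no new geometric element arises and C9=C10 stays E, while the zinc variant avoids Ph3PBr2, which could attack the allylic silyl ether.

Step 9
Reactants: 14 gem-dibromoalkene
Product: 16 tert-butyl{[(2E)-5-[(4R)-4-(tert-butyldimethylsilyloxy)-2,6,6-trimethylcyclohex-1-en-1-yl]-3-methylpent-2-en-4-yn-1-yl]oxy}dimethylsilane (C15 enyne bis-silyl ether), via 1-bromo-1-lithioalkene carbenoid 15 (not isolated)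
Conditions: n-BuLi (1.15 equiv), hexane, −78 → −20 °C
Reagents that add atoms: none
Why: Br/Li exchange on either bromine of 14 gives the 1-bromo-1-lithioalkene 15, and as LiBr leaves, the sp2 carbon anti to the departing bromide (ring A C6, or C9 of the side chain) shifts to the carbenoid carbon, so that either migration ends in the same C6–C7≡C8–C9 array; this is the Fritsch–Buttenberg–Wiechell rearrangement in its carbenoid form, closest in precedent to the butyllithium-induced conversion of 2,2-diaryl-, 2-alkynyl- and 2-alkenyl-1,1-dibromoalkenes into internal alkynes. No ring is closed and no stereocentre is formed; the C3 silyloxy centre is remote and untouched. The migrating carbon keeps its configuration and the C9=C10 bond is never part of an allylic anion or cation, so the E geometry of 14 is carried over unchanged. The selectivity needed is the 1,2-shift over 1,5 C–H insertion into the C1 methyl groups and over protonation or butylation of 15; two sp2 substituents of high migratory aptitude, a lithium-bound carbenoid instead of a free carbene, a hydrocarbon solvent and low temperature all favour the shift. Silyl ethers do not react with n-BuLi at −78 °C.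

Step 10
Reactants: 16 C15 enyne bis-silyl ether
Product: 17 (1R)-4-[(3E)-5-hydroxy-3-methylpent-3-en-1-yn-1-yl]-3,5,5-trimethylcyclohex-3-en-1-ol (C15 enyne diol)
Conditions: Bu4NF (3 equiv), THF, 0 °C → rt, dark
Reagents that add atoms: none
Why: Fluoride cleaves both Si–O bonds; removing both silyl groups here makes a selective mono-desilylation unnecessary and avoids a deprotection on the C40 polyene.

Step 11
Reactants: 17 C15 enyne diol
Product: 18 (2E)-5-[(4R)-4-hydroxy-2,6,6-trimethylcyclohex-1-en-1-yl]-3-methylpent-2-en-4-ynal (C15 hydroxy enynal)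
Conditions: MnO2 (activated, excess), CH2Cl2, rt, dark
Reagents that add atoms: none
Why: MnO2 oxidises only the allylic primary alcohol (chemoselective allylic oxidation), the ring hydroxyl group not being allylic, and the neutral conditions in the dark should leave the 9E bond in place.

Step 12
Reactants: 19 (R)-α-ionone, 20 vinylmagnesium bromide
Product: 21 (1E)-3-methyl-1-[(1R)-2,6,6-trimethylcyclohex-2-en-1-yl]penta-1,4-dien-3-ol (vinyl-α-ionol, both C3 epimers)
Conditions: CH2=CHMgBr (1.2 equiv), THF, −30 → 0 °C; aq. NH4Cl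
Reagents that add atoms: none
Why: 1,2-Addition of the vinyl Grignard reagent to the enone carbonyl at low temperature; the C6' centre is not enolised and the new carbinol centre disappears in step 13.

Step 13
Reactants: 21 vinyl-α-ionol
Product: 22 [(2E,4E)-3-methyl-5-[(1R)-2,6,6-trimethylcyclohex-2-en-1-yl]penta-2,4-dien-1-yl]triphenylphosphonium bromide (ring B C15 salt)
Conditions: PPh3·HBr, MeOH, rt; crystallisation
Reagents that add atoms: triphenylphosphine hydrobromide, Br.c1ccc(cc1)P(c1ccccc1)c1ccccc1
Why: Acid ionises the tertiary bis-allylic alcohol to a pentadienyl cation that PPh3 captures at the unhindered primary terminus (allylic transposition to the phosphonium salt); the 9'E isomer is favoured and C6' is not involved.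

Step 14
Reactants: 22 ring B C15 salt, 23 (2E,4E,6E)-2,7-dimethylocta-2,4,6-trienedial (C10 dialdehyde)
Product: 25 (2E,4E,6E,8E,10E,12E)-2,7,11-trimethyl-13-[(1R)-2,6,6-trimethylcyclohex-2-en-1-yl]trideca-2,4,6,8,10,12-hexaenal (C25 aldehyde), via C15 phosphonium ylide 24 (not isolated)
Conditions: NaN(SiMe3)2, THF, −78 °C; ylide added to 23 (3 equiv), −78 → 0 °C; then I2 (cat.), heptane, rt, daylight
Reagents that add atoms: none
Why: Wittig olefination of one formyl group of the dialdehyde, which is kept in excess and is more electrophilic than the product so that mono-condensation prevails; the new C11'=C12' bond is equilibrated to E by iodine catalysis, which does not touch C6'.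

Step 15
Reactants: 25 C25 aldehyde
Product: 26 (2E,4E,6E,8E,10E,12E)-2,7,11-trimethyl-13-[(1R)-2,6,6-trimethylcyclohex-2-en-1-yl]trideca-2,4,6,8,10,12-hexaen-1-ol (C25 alcohol)
Conditions: NaBH4, MeOH/THF, 0 °C, dark
Reagents that add atoms: none
Why: Borohydride reduces the polyenal 1,2 to the primary allylic alcohol without touching the polyene.

Step 16
Reactants: 26 C25 alcohol
Product: 27 [(2E,4E,6E,8E,10E,12E)-2,7,11-trimethyl-13-[(1R)-2,6,6-trimethylcyclohex-2-en-1-yl]trideca-2,4,6,8,10,12-hexaen-1-yl]triphenylphosphonium bromide (ring B C25 salt)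
Conditions: PPh3·HBr, MeOH/CH2Cl2, 0 °C → rt, dark
Reagents that add atoms: triphenylphosphine hydrobromide, Br.c1ccc(cc1)P(c1ccccc1)c1ccccc1
Why: As in step 13, the allylic alcohol is ionised and PPh3 adds to the primary terminus C12 of the delocalised cation, the way retinyl phosphonium salts are made from retinol.

Step 17
Reactants: 27 ring B C25 salt, 18 C15 hydroxy enynal
Product: 29 (3R,6'R)-7,8-didehydro-β,ε-caroten-3-ol (crocoxanthin, CNP0322200.1), via C25 phosphonium ylide 28 (not isolated)
Conditions: NaN(SiMe3)2, THF, −78 °C; then 18, −78 → 0 °C, dark; crude warmed in heptane, 50 °C, dark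
Reagents that add atoms: none
Why: Wittig olefination forms C11=C12 with the 9E enyne in the electrophile, never in an allylic anion; the ylide is too weak a base to deprotonate the C3 hydroxyl group, and the hindered 11Z isomer should revert to E on gentle warming while the unhindered 9E bond stays.

**Compound list**

1 | ketoisophorone (2,6,6-trimethylcyclohex-2-ene-1,4-dione) | CC1=CC(=O)CC(C)(C)C1=O | starting material
2 | (6R)-2,2,6-trimethylcyclohexane-1,4-dione | O=C1[C@H](C)CC(=O)CC1(C)C | intermediate
3 | (4R,6R)-4-hydroxy-2,2,6-trimethylcyclohexan-1-one | O=C1[C@H](C)C[C@@H](O)CC1(C)C | intermediate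
4 | (4R,6R)-4-(tert-butyldimethylsilyloxy)-2,2,6-trimethylcyclohexan-1-one | O=C1[C@H](C)C[C@@H](O[Si](C)(C)C(C)(C)C)CC1(C)C | intermediate
5 | lithium (4R)-4-(tert-butyldimethylsilyloxy)-2,6,6-trimethylcyclohex-1-en-1-olate (lithium enolate, not isolated) | [Li]OC1=C(C)C[C@@H](O[Si](C)(C)C(C)(C)C)CC1(C)C | intermediate
6 | (4R)-4-(tert-butyldimethylsilyloxy)-2,6,6-trimethylcyclohex-1-en-1-yl trifluoromethanesulfonate | FC(F)(F)S(=O)(=O)OC1=C(C)C[C@@H](O[Si](C)(C)C(C)(C)C)CC1(C)C | intermediate
7 | (tert-butyldimethylsilyloxy)acetaldehyde | O=CCO[Si](C)(C)C(C)(C)C | starting material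
8 | 2-(triphenylphosphoranylidene)propanal | CC(C=O)=P(c1ccccc1)(c1ccccc1)c1ccccc1 | starting material
9 | (2E)-4-(tert-butyldimethylsilyloxy)-2-methylbut-2-enal | O=C/C(C)=C/CO[Si](C)(C)C(C)(C)C | intermediate
10 | [(4R)-4-(tert-butyldimethylsilyloxy)-2,6,6-trimethylcyclohex-1-en-1-yl]chromium dichloride (not isolated) | Cl[Cr](Cl)C1=C(C)C[C@@H](O[Si](C)(C)C(C)(C)C)CC1(C)C | intermediate
11 | (2E)-4-(tert-butyldimethylsilyloxy)-1-[(4R)-4-(tert-butyldimethylsilyloxy)-2,6,6-trimethylcyclohex-1-en-1-yl]-2-methylbut-2-en-1-ol (both C1 epimers) | OC(C1=C(C)C[C@@H](O[Si](C)(C)C(C)(C)C)CC1(C)C)/C(C)=C/CO[Si](C)(C)C(C)(C)C | intermediate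
12 | (2E)-4-(tert-butyldimethylsilyloxy)-1-[(4R)-4-(tert-butyldimethylsilyloxy)-2,6,6-trimethylcyclohex-1-en-1-yl]-2-methylbut-2-en-1-one | O=C(C1=C(C)C[C@@H](O[Si](C)(C)C(C)(C)C)CC1(C)C)/C(C)=C/CO[Si](C)(C)C(C)(C)C | intermediate
13 | carbon tetrabromide | BrC(Br)(Br)Br | starting material
14 | (4R)-1-[(3E)-1,1-dibromo-5-(tert-butyldimethylsilyloxy)-3-methylpenta-1,3-dien-2-yl]-4-(tert-butyldimethylsilyloxy)-2,6,6-trimethylcyclohex-1-ene | BrC(Br)=C(C1=C(C)C[C@@H](O[Si](C)(C)C(C)(C)C)CC1(C)C)/C(C)=C/CO[Si](C)(C)C(C)(C)C | intermediate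
15 | 1-bromo-1-lithioalkene carbenoid from 14 (either geometry at the carbenoid carbon, not isolated) | [Li]C(Br)=C(C1=C(C)C[C@@H](O[Si](C)(C)C(C)(C)C)CC1(C)C)/C(C)=C/CO[Si](C)(C)C(C)(C)C | intermediate
16 | tert-butyl{[(2E)-5-[(4R)-4-(tert-butyldimethylsilyloxy)-2,6,6-trimethylcyclohex-1-en-1-yl]-3-methylpent-2-en-4-yn-1-yl]oxy}dimethylsilane | CC(C)(C)[Si](C)(C)OC/C=C(\C)C#CC1=C(C)C[C@@H](O[Si](C)(C)C(C)(C)C)CC1(C)C | intermediate
17 | (1R)-4-[(3E)-5-hydroxy-3-methylpent-3-en-1-yn-1-yl]-3,5,5-trimethylcyclohex-3-en-1-ol | OC/C=C(\C)C#CC1=C(C)C[C@@H](O)CC1(C)C | intermediate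
18 | (2E)-5-[(4R)-4-hydroxy-2,6,6-trimethylcyclohex-1-en-1-yl]-3-methylpent-2-en-4-ynal | O=C/C=C(\C)C#CC1=C(C)C[C@@H](O)CC1(C)C | intermediate
19 | (R)-α-ionone ((3E)-4-[(1R)-2,6,6-trimethylcyclohex-2-en-1-yl]but-3-en-2-one) | CC1=CCCC(C)(C)[C@H]1/C=C/C(C)=O | starting material
20 | vinylmagnesium bromide | C=C[Mg]Br | starting material
21 | (1E)-3-methyl-1-[(1R)-2,6,6-trimethylcyclohex-2-en-1-yl]penta-1,4-dien-3-ol (both C3 epimers) | CC1=CCCC(C)(C)[C@H]1/C=C/C(C)(O)C=C | intermediate
22 | [(2E,4E)-3-methyl-5-[(1R)-2,6,6-trimethylcyclohex-2-en-1-yl]penta-2,4-dien-1-yl]triphenylphosphonium bromide | CC1=CCCC(C)(C)[C@H]1/C=C/C(C)=C/C[P+](c1ccccc1)(c1ccccc1)c1ccccc1.[Br-] | intermediate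
23 | (2E,4E,6E)-2,7-dimethylocta-2,4,6-trienedial | O=C/C(C)=C/C=C/C=C(C)/C=O | starting material
24 | C15 phosphonium ylide from 22 (not isolated) | CC1=CCCC(C)(C)[C@H]1/C=C/C(C)=C/C=P(c1ccccc1)(c1ccccc1)c1ccccc1 | intermediate
25 | (2E,4E,6E,8E,10E,12E)-2,7,11-trimethyl-13-[(1R)-2,6,6-trimethylcyclohex-2-en-1-yl]trideca-2,4,6,8,10,12-hexaenal | CC1=CCCC(C)(C)[C@H]1/C=C/C(C)=C/C=C/C(C)=C/C=C/C=C(C)/C=O | intermediate
26 | (2E,4E,6E,8E,10E,12E)-2,7,11-trimethyl-13-[(1R)-2,6,6-trimethylcyclohex-2-en-1-yl]trideca-2,4,6,8,10,12-hexaen-1-ol | CC1=CCCC(C)(C)[C@H]1/C=C/C(C)=C/C=C/C(C)=C/C=C/C=C(C)/CO | intermediate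
27 | [(2E,4E,6E,8E,10E,12E)-2,7,11-trimethyl-13-[(1R)-2,6,6-trimethylcyclohex-2-en-1-yl]trideca-2,4,6,8,10,12-hexaen-1-yl]triphenylphosphonium bromide | CC1=CCCC(C)(C)[C@H]1/C=C/C(C)=C/C=C/C(C)=C/C=C/C=C(C)/C[P+](c1ccccc1)(c1ccccc1)c1ccccc1.[Br-] | intermediate
28 | C25 phosphonium ylide from 27 (not isolated) | CC1=CCCC(C)(C)[C@H]1/C=C/C(C)=C/C=C/C(C)=C/C=C/C=C(C)/C=P(c1ccccc1)(c1ccccc1)c1ccccc1 | intermediate
29 | (3R,6'R)-7,8-didehydro-β,ε-caroten-3-ol (crocoxanthin, CNP0322200.1) | CC1=CCCC(C)(C)[C@H]1/C=C/C(C)=C/C=C/C(C)=C/C=C/C=C(C)/C=C/C=C(\C)C#CC1=C(C)C[C@@H](O)CC1(C)C | target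

**Step count**

Total: 17 steps. Longest linear sequence: 11 steps (steps 1–4, 6–11 and 17). Step 5 and steps 12–16 are side branches.

**Steps most likely to fail**

Step 9 (key step). The carbenoid 15 may be diverted before the 1,2-shift: insertion into a C–H bond of the C1 methyl groups, capture of a proton, or alkylation by the butyl bromide formed in the exchange. The exchange may also stall on the crowded alkene. The fallback sets out from enol triflate 6 and comes back at 16. Commercial (E)-3-methylpent-2-en-4-yn-1-ol F1 is silylated (TBSCl, imidazole, DMF, rt) to tert-butyl{[(2E)-3-methylpent-2-en-4-yn-1-yl]oxy}dimethylsilane F2. Sonogashira coupling of F2 with 6 (Pd(PPh3)4, CuI, i-Pr2NH, DMF, rt, dark) forms the C6–C7 bond directly and gives 16, after which the route continues with step 10. This path exposes the finished ene-yne-ene to zerovalent palladium, copper and amine, where 9E can drift, which is why it is only the reserve.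

Step 8. The bulky ylide may fail to reach the carbonyl carbon, which is shielded by the twisted tetrasubstituted ring alkene on one side and the α-methyl alkenyl group on the other. Long reaction times may then lead to reversible conjugate addition of the phosphine or loss of the allylic silyl ether. The fallback sets out from dienone 12 and comes back at 14. The small carbenoid LiCHBr2 (CH2Br2, LiN(i-Pr)2, THF, −78 °C, ketone present) adds 1,2 to give 1,1-dibromo-5-(tert-butyldimethylsilyloxy)-2-[(4R)-4-(tert-butyldimethylsilyloxy)-2,6,6-trimethylcyclohex-1-en-1-yl]-3-methylpent-3-en-2-ol F3. Syn-dehydration of F3 with the Burgess reagent (methyl N-(triethylammoniosulfonyl)carbamate, toluene, 50 °C) can only take the hydrogen of the CHBr2 group and leads back to 14.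

Step 17. The new C11=C12 bond may form with poor E/Z selectivity, and the warming used to correct it, or traces of base acting on the enynal, may erode the 9E geometry. The fallback sets out from C25 alcohol 26 and comes back at 29. Mitsunobu reaction with 1-phenyl-1H-tetrazole-5-thiol (PPh3, DIAD, THF, 0 °C) gives the C25 tetrazolyl sulfide F4. Oxidation ((NH4)6Mo7O24 cat., H2O2, EtOH, 0 °C) gives the C25 tetrazolyl sulfone F5. Julia–Kocienski olefination of F5 with 18 (KN(SiMe3)2, DME, −60 °C → rt, dark) gives 29 under kinetic control at low temperature, without a phosphonium ylide.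

**Further compounds**

F1 | step 9 | (E)-3-methylpent-2-en-4-yn-1-ol | OC/C=C(\C)C#C
F2 | step 9 | tert-butyl{[(2E)-3-methylpent-2-en-4-yn-1-yl]oxy}dimethylsilane | CC(C)(C)[Si](C)(C)OC/C=C(\C)C#C
F3 | step 8 | 1,1-dibromo-5-(tert-butyldimethylsilyloxy)-2-[(4R)-4-(tert-butyldimethylsilyloxy)-2,6,6-trimethylcyclohex-1-en-1-yl]-3-methylpent-3-en-2-ol (3E, both C2 epimers) | OC(C(Br)Br)(C1=C(C)C[C@@H](O[Si](C)(C)C(C)(C)C)CC1(C)C)/C(C)=C/CO[Si](C)(C)C(C)(C)C
F4 | step 17 | 1-phenyl-5-{[(2E,4E,6E,8E,10E,12E)-2,7,11-trimethyl-13-[(1R)-2,6,6-trimethylcyclohex-2-en-1-yl]trideca-2,4,6,8,10,12-hexaen-1-yl]sulfanyl}-1H-tetrazole | CC1=CCCC(C)(C)[C@H]1/C=C/C(C)=C/C=C/C(C)=C/C=C/C=C(C)/CSc1nnnn1-c1ccccc1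
F5 | step 17 | 1-phenyl-5-{[(2E,4E,6E,8E,10E,12E)-2,7,11-trimethyl-13-[(1R)-2,6,6-trimethylcyclohex-2-en-1-yl]trideca-2,4,6,8,10,12-hexaen-1-yl]sulfonyl}-1H-tetrazole | CC1=CCCC(C)(C)[C@H]1/C=C/C(C)=C/C=C/C(C)=C/C=C/C=C(C)/CS(=O)(=O)c1nnnn1-c1ccccc1
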